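**Retrosynthetic overview**

1. Numbering used throughout: ring C1 (CH–OH), C2 (CH–O‑angeloyl), C3 (C(CH3)OH), C4 (CHCl), C5 (CH2), C6 (CH carrying the side chain); side chain C7(=C14H2)–C8(O‑angeloyl)–C9H2–C10/C11 oxirane (C11 bears two CH3).
2. The oxirane is disconnected last (Shi epoxidation of C10=C11, step 17). The cyclohexane is then opened at C1–C6: the C1 carbinol is homoallylic to the exocyclic C7=C14 methylene, so C1(OH)–C6(H)–C7(=C14H2) is the retron of a carbonyl allylation, and the cis relation (axial C1–OH, equatorial C6 branch) is what a Z‑type allylboronate gives through a closed chair transition state.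
3. The seco‑precursor is an acyclic C1 aldehyde carrying a (Z)‑C6=C7 alkenyl iodide and both angelates. One Negishi borylmethylation converts it into the allylboronate, which closes the ring, sets C1 and C6, creates the C7=C14 methylene and frees C1–OH.
4. The iodide comes from a C6≡C7 alkyne (C1–C7 alkyne plus C8–C13 Weinreb amide, Noyori reduction for C8, hydroxyl‑directed trans‑hydrostannation/iodination). The ring centres are relayed from one catalytically set centre: C4 (organocatalytic α‑chlorination) → C2 (γ‑alkoxyallylboration) → C3 (chelation/Cornforth‑controlled CH3MgBr addition) → C1 and C6 (key step).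
5. Ring order: temporary 1,3,2‑dioxasilinane over O1/O3 (steps 7–14) → cyclohexane (step 16) → oxirane (step 17).

Key step: step 16

Remark: the tetrahydropyranyl acetal carbon is uncontrolled, so compounds 3–12 and 16–20 are epimer mixtures at that carbon (drawn without a descriptor there) that converge in step 12; compounds 1, 3 and 13 and all reagents named are taken as commercial.

**Route**

Step 1
Reactants: 1 pent-4-ynal
Product: 2 (2S)-2-chloropent-4-ynal
Conditions: N-chlorosuccinimide, 2,5-diphenylpyrrolidine (10 mol%; the enantiomer that delivers the 2S chloride, expected to be (2R,5R)), CH2Cl2, 0 °C to rt; short silica plug, used at once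
Reagents that add atoms: N-chlorosuccinimide, O=C1CCC(=O)N1Cl
Why: Enamine‑mediated organocatalytic α‑chlorination of an aldehyde, in which the C2‑symmetric amine shields one enamine face so that chlorine is delivered to give the 2S centre (C4 of the target), the only ring stereocentre set by catalysis; the configurationally labile product is not stored.

Step 2
Reactants: 3 2-(prop-2-en-1-yloxy)oxane
Product: 5 2-[(2Z)-3-(oxan-2-yloxy)prop-2-en-1-yl]-4,4,5,5-tetramethyl-1,3,2-dioxaborolane, via Z-oxyallyllithium 4 (not isolated)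
Conditions: sec-BuLi, THF, −78 °C; 2-isopropoxy-4,4,5,5-tetramethyl-1,3,2-dioxaborolane, −78 °C to rt; HCl in Et2O (1 equiv)
Reagents that add atoms: 2-isopropoxy-4,4,5,5-tetramethyl-1,3,2-dioxaborolane, CC(C)OB1OC(C)(C)C(C)(C)O1
Why: Lithiation–borylation of an allyl acetal ether: deprotonation gives the internally chelated Z‑oxyallyllithium, which is borylated at the carbon remote from oxygen, fixing the Z enol ether geometry needed for a syn addition; no stereocentre is formed.

Step 3
Reactants: 2 (2S)-2-chloropent-4-ynal; 5 Z-γ-(oxan-2-yloxy)allylboronate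
Product: 7 (3S,4R,5S)-5-chloro-3-(oxan-2-yloxy)oct-1-en-7-yn-4-ol, via borate ester 6 (not isolated)
Conditions: CH2Cl2, 4 Å molecular sieves, 0 °C to rt; aq. NaHCO3 work-up
Reagents that add atoms: none
Why: γ‑Alkoxyallylboration through a chair Zimmerman–Traxler transition state: the Z enol ether gives the 3,4‑syn alkoxy alcohol and the α‑chloro centre directs attack to the Cornforth (polar Felkin–Anh) face (4,5‑anti), which together fix the new 3S centre (C2 of the target) relative to C4; the carbinol centre is deleted in step 4.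

Step 4
Reactants: 7 (3S,4R,5S)-5-chloro-3-(oxan-2-yloxy)oct-1-en-7-yn-4-ol
Product: 8 (3S,5S)-5-chloro-3-(oxan-2-yloxy)oct-1-en-7-yn-4-one
Conditions: Dess–Martin periodinane, NaHCO3, CH2Cl2, 0 °C; used at once
Reagents that add atoms: none
Why: Dess–Martin oxidation under buffered, neutral conditions removes the dispensable carbinol centre and provides the ketone for a doubly controlled methyl addition; the two α‑centres should not enolise at this temperature.

Step 5
Reactants: 8 (3S,5S)-5-chloro-3-(oxan-2-yloxy)oct-1-en-7-yn-4-one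
Product: 9 (3S,4S,5S)-5-chloro-4-methyl-3-(oxan-2-yloxy)oct-1-en-7-yn-4-ol
Conditions: MeMgBr (3 equiv), THF, −78 °C; aq. NH4Cl
Reagents that add atoms: methylmagnesium bromide, C[Mg]Br
Why: Chelation‑controlled Grignard addition (Cram chelate): magnesium bridges the ketone and α‑acetal oxygens so that CH3 attacks the face away from the vinyl group, and this is also the Cornforth/polar Felkin–Anh face with respect to the α′‑chlorine, so both elements should give the 4S tertiary carbinol (C3 of the target).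

Step 6
Reactants: 9 (3S,4S,5S)-5-chloro-4-methyl-3-(oxan-2-yloxy)oct-1-en-7-yn-4-ol
Product: 11 (2S,3S,4S)-4-chloro-3-methyl-2-(oxan-2-yloxy)hept-6-yne-1,3-diol, via aldehyde 10 (not isolated)
Conditions: O3, CH2Cl2/MeOH, −78 °C (indicator dye); then NaBH4, −78 to 0 °C
Reagents that add atoms: ozone, [O-][O+]=O
Why: Ozonolysis with reductive NaBH4 work‑up: the vinyl group reacts far faster than the terminal alkyne, acetal and chloride, and borohydride reduces aldehyde 10 in situ to the primary alcohol that later becomes the C1 aldehyde; no stereocentre is touched.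

Step 7
Reactants: 11 (2S,3S,4S)-4-chloro-3-methyl-2-(oxan-2-yloxy)hept-6-yne-1,3-diol
Product: 12 (4S,5S)-2,2-di-tert-butyl-4-[(1S)-1-chlorobut-3-yn-1-yl]-4-methyl-5-(oxan-2-yloxy)-1,3,2-dioxasilinane
Conditions: tBu2Si(OTf)2, 2,6-lutidine, CH2Cl2, 0 °C to rt
Reagents that add atoms: di-tert-butylsilyl bis(trifluoromethanesulfonate), CC(C)(C)[Si](OS(=O)(=O)C(F)(F)F)(OS(=O)(=O)C(F)(F)F)C(C)(C)C
Why: Cyclic silylene protection of the 1,3‑diol masks the primary and tertiary hydroxyls in one six‑membered ring, removing acidic protons before the acetylide step and preventing base‑induced closure of the chlorohydrin.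

Step 8
Reactants: 13 4-methylpent-3-enoic acid
Product: 15 N-methoxy-N,4-dimethylpent-3-enamide, via acyl imidazole 14 (not isolated)
Conditions: 1,1'-carbonyldiimidazole, CH2Cl2, rt; then MeNHOMe·HCl, rt
Reagents that add atoms: N,O-dimethylhydroxylamine hydrochloride, CNOC.Cl
Why: Weinreb amide formation through the acyl imidazole; the mild, base‑free activation should avoid migration of the β,γ double bond.

Step 9
Reactants: 12 silylene-protected alkyne; 15 N-methoxy-N,4-dimethylpent-3-enamide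
Product: 17 (9S)-9-chloro-9-[(4S,5S)-2,2-di-tert-butyl-4-methyl-5-(oxan-2-yloxy)-1,3,2-dioxasilinan-4-yl]-2-methylnon-2-en-6-yn-5-one, via lithium acetylide 16 (not isolated)
Conditions: n-BuLi (1.05 equiv), THF, −78 °C; then 15, −78 to −20 °C; aq. NH4Cl
Reagents that add atoms: none
Why: Acylation of a lithium acetylide by a Weinreb amide: the chelated tetrahedral intermediate stops at the ketone stage, and alkyne deprotonation is much faster than any reaction of the secondary chloride, silylene or acetal.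

Step 10
Reactants: 17 alkynyl ketone
Product: 18 (5S,9S)-9-chloro-9-[(4S,5S)-2,2-di-tert-butyl-4-methyl-5-(oxan-2-yloxy)-1,3,2-dioxasilinan-4-yl]-2-methylnon-2-en-6-yn-5-ol
Conditions: RuCl[(S,S)-TsDPEN](p-cymene) (2 mol%), propan-2-ol, rt
Reagents that add atoms: none
Why: Noyori asymmetric transfer hydrogenation of an alkynyl ketone: the (S,S)‑catalyst should deliver hydride to the face that gives the 5S propargylic alcohol (C8 of the target) under catalyst control, with alkenes and the alkyne left unreduced.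

Step 11
Reactants: 18 propargylic alcohol
Product: 20 (5S,6Z,9S)-9-chloro-9-[(4S,5S)-2,2-di-tert-butyl-4-methyl-5-(oxan-2-yloxy)-1,3,2-dioxasilinan-4-yl]-6-iodo-2-methylnona-2,6-dien-5-ol, via alkenylstannane 19 (not isolated)
Conditions: [Cp*RuCl]4 (2.5 mol%), Bu3SnH (1.1 equiv), CH2Cl2, rt; then I2 (1.1 equiv), −78 to 0 °C; aq. Na2S2O3
Reagents that add atoms: iodine, II
Why: Hydroxyl‑directed ruthenium‑catalysed trans‑hydrostannation puts tin on the alkyne carbon next to the carbinol (C7) and hydrogen on C6 anti to it, and iododestannylation proceeds with retention, so iodine ends cis to C5, the geometry the key step needs.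

Step 12
Reactants: 20 alkenyl iodide
Product: 21 (4S,5S)-2,2-di-tert-butyl-4-[(1S,3Z,5S)-1-chloro-5-hydroxy-4-iodo-8-methylnona-3,7-dien-1-yl]-4-methyl-1,3,2-dioxasilinan-5-ol
Conditions: pyridinium p-toluenesulfonate (0.2 equiv), MeOH, 40 °C
Reagents that add atoms: none
Why: Acid‑catalysed transacetalisation removes the tetrahydropyranyl group as 2‑methoxyoxane, leaves the silylene, alkenyl iodide and trisubstituted alkene untouched, and merges the acetal epimers into one compound.

Step 13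
Reactants: 21 silylene-protected diol
Product: 22 (4S,5S)-2,2-di-tert-butyl-4-[(1S,3Z,5S)-1-chloro-4-iodo-8-methyl-5-{[(2Z)-2-methylbut-2-enoyl]oxy}nona-3,7-dien-1-yl]-4-methyl-1,3,2-dioxasilinan-5-yl (2Z)-2-methylbut-2-enoate
Conditions: angelic acid (6 equiv), 2,4,6-trichlorobenzoyl chloride (6 equiv), Et3N, toluene, rt; then 21, 75 °C
Reagents that add atoms: angelic acid ((2Z)-2-methylbut-2-enoic acid), C/C=C(/C)C(=O)O
Why: Yamaguchi‑type mixed‑anhydride esterification run without DMAP acylates both hindered secondary alcohols (O2 and O8) while avoiding Z‑to‑E isomerisation to tiglates; the tertiary oxygen is masked in the silylene, so no chlorohydrin closure can occur.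

Step 14
Reactants: 22 bis-angelate silylene
Product: 23 (2S,3S,4S,6Z,8S)-4-chloro-1,3-dihydroxy-7-iodo-3,11-dimethyldodeca-6,10-diene-2,8-diyl bis[(2Z)-2-methylbut-2-enoate]
Conditions: HF·pyridine, pyridine, THF, 0 °C to rt
Reagents that add atoms: none
Why: Fluoride cleavage of the two Si–O bonds (silylene deprotection) under pyridine buffering frees the primary C1–OH and tertiary C3–OH without touching esters, chloride or alkenyl iodide.

Step 15
Reactants: 23 diol bis-angelate
Product: 24 (2R,3S,4S,6Z,8S)-4-chloro-3-hydroxy-7-iodo-3,11-dimethyl-1-oxododeca-6,10-diene-2,8-diyl bis[(2Z)-2-methylbut-2-enoate]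
Conditions: Dess–Martin periodinane (1.3 equiv), NaHCO3, CH2Cl2, 0 °C; used at once
Reagents that add atoms: none
Why: Dess–Martin oxidation, in which only the primary carbinol can be oxidised and the buffer keeps the α‑acyloxy aldehyde from epimerising (the descriptor at C2 changes to R by priority only).

Step 16
Reactants: 24 iodo aldehyde
Product: 27 (1S,2S,3S,4S,6R,8S)-4-chloro-1,3-dihydroxybisabola-7(14),10-diene-2,8-diyl bis[(2Z)-2-methylbut-2-enoate], via allylboronate aldehyde 25 (not isolated), via cyclic borate 26 (not isolated)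
Conditions: IZnCH2Bpin (3 equiv, from ICH2Bpin and Zn dust in THF), Pd(PPh3)4 (5 mol%), THF, rt; then pH 7 buffer/aq. NH4Cl
Reagents that add atoms: (pinacolatoboryl)methylzinc iodide, I[Zn]CB1OC(C)(C)C(C)(C)O1
Why: Oxidative addition of zerovalent palladium to the alkenyl iodide, transmetalation with the borylmethylzinc reagent and reductive elimination (Negishi coupling, retention of alkene geometry) should give allylboronate 25 with CH2Bpin cis to C5, which is trapped at once by the C1 aldehyde in an intramolecular allylboration, the closest known type being the stereospecific cyclisation of ω‑formyl Z‑allylboronates. The cyclohexane closes by attack of C6 on C1 in a 6‑exo‑trig mode through a bicyclic chair–chair Zimmerman–Traxler transition state, with allylic transposition that creates the C7=C14 methylene and delivers C1–O as pinacol borate 26, hydrolysed on work‑up. Because CH2B and C5 are cis on the configurationally stable pinacol allylboronate, C5 is axial and C2 equatorial on the boron‑containing chair, which forces C1–O axial and the C7 branch equatorial on the new ring, i.e. the cis C1–OH/C6 relation. The face is decided by the C2–C4 centres: the chair leading to 1S,6R keeps C3–CH3 and the C2 angelate equatorial, has C2–O antiperiplanar to the forming bond (polar Felkin–Anh) and lets the axial C3–OH hydrogen‑bond to the carbonyl oxygen, whereas the other chair needs a 1,3‑diaxial CH3/C=O contact. The step needs geometric integrity of the alkene (secured by the stereospecific coupling and the slow 1,3‑boratropic shift of pinacol boronates) and chemoselectivity (alkylzinc iodides do not add to aldehydes; the secondary chloride, the esters and the C10=C11 alkene are inert).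

Step 17
Reactants: 27 ring-closed diene
Product: 28 CNP0158207.1, (1S,2S,3S,4S,6R,8S,10R)-4-chloro-10,11-epoxy-1,3-dihydroxybisabol-7(14)-ene-2,8-diyl bis[(2Z)-2-methylbut-2-enoate]
Conditions: D-fructose-derived ketone of the Shi epoxidation (1,2:4,5-di-O-isopropylidene-β-D-erythro-2,3-hexodiulo-2,6-pyranose, 3 equiv), KHSO5 (Oxone), NaHCO3, Bu4NHSO4 (cat.), MeCN–aq. Na2H2EDTA, pH 7–8, 0 °C
Reagents that add atoms: potassium peroxymonosulfate, [K+].[O-]S(=O)(=O)OO
Why: Shi epoxidation (chiral dioxirane, spiro transition state): reagent control should deliver oxygen to the face of the trisubstituted C10=C11 bond that gives 10R; the pH 7–8 variant keeps the trans‑diaxial chlorohydrin from closing, and the electron‑poor angelate alkenes and the allylically deactivated 1,1‑disubstituted C7=C14 alkene react far more slowly.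

**Compound list**

1 | pent-4-ynal | C#CCCC=O | starting material
2 | (2S)-2-chloropent-4-ynal | C#CC[C@H](Cl)C=O | intermediate
3 | 2-(prop-2-en-1-yloxy)oxane | C=CCOC1CCCCO1 | starting material
4 | [(2Z)-3-(oxan-2-yloxy)prop-2-en-1-yl]lithium (chelated Z-oxyallyl anion) | [Li]C/C=C\OC1CCCCO1 | intermediate (not isolated)
5 | 2-[(2Z)-3-(oxan-2-yloxy)prop-2-en-1-yl]-4,4,5,5-tetramethyl-1,3,2-dioxaborolane | CC1(C)OB(C/C=C\OC2CCCCO2)OC1(C)C | intermediate
6 | 2-{[(3S,4R,5S)-5-chloro-3-(oxan-2-yloxy)oct-1-en-7-yn-4-yl]oxy}-4,4,5,5-tetramethyl-1,3,2-dioxaborolane | C#CC[C@H](Cl)[C@H](OB1OC(C)(C)C(C)(C)O1)[C@@H](OC2CCCCO2)C=C | intermediate (not isolated)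
7 | (3S,4R,5S)-5-chloro-3-(oxan-2-yloxy)oct-1-en-7-yn-4-ol | C#CC[C@H](Cl)[C@H](O)[C@@H](OC1CCCCO1)C=C | intermediate
8 | (3S,5S)-5-chloro-3-(oxan-2-yloxy)oct-1-en-7-yn-4-one | C#CC[C@H](Cl)C(=O)[C@@H](OC1CCCCO1)C=C | intermediate
9 | (3S,4S,5S)-5-chloro-4-methyl-3-(oxan-2-yloxy)oct-1-en-7-yn-4-ol | C#CC[C@H](Cl)[C@@](C)(O)[C@@H](OC1CCCCO1)C=C | intermediate
10 | (2R,3S,4S)-4-chloro-3-hydroxy-3-methyl-2-(oxan-2-yloxy)hept-6-ynal | C#CC[C@H](Cl)[C@@](C)(O)[C@@H](OC1CCCCO1)C=O | intermediate (not isolated)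
11 | (2S,3S,4S)-4-chloro-3-methyl-2-(oxan-2-yloxy)hept-6-yne-1,3-diol | C#CC[C@H](Cl)[C@@](C)(O)[C@@H](OC1CCCCO1)CO | intermediate
12 | (4S,5S)-2,2-di-tert-butyl-4-[(1S)-1-chlorobut-3-yn-1-yl]-4-methyl-5-(oxan-2-yloxy)-1,3,2-dioxasilinane | C#CC[C@H](Cl)[C@@]1(C)O[Si](C(C)(C)C)(C(C)(C)C)OC[C@@H]1OC2CCCCO2 | intermediate
13 | 4-methylpent-3-enoic acid | CC(C)=CCC(=O)O | starting material
14 | 1-(1H-imidazol-1-yl)-4-methylpent-3-en-1-one | CC(C)=CCC(=O)n1ccnc1 | intermediate (not isolated)
15 | N-methoxy-N,4-dimethylpent-3-enamide | CC(C)=CCC(=O)N(C)OC | intermediate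
16 | [(4S)-4-chloro-4-{(4S,5S)-2,2-di-tert-butyl-4-methyl-5-(oxan-2-yloxy)-1,3,2-dioxasilinan-4-yl}but-1-yn-1-yl]lithium | [Li]C#CC[C@H](Cl)[C@@]1(C)O[Si](C(C)(C)C)(C(C)(C)C)OC[C@@H]1OC2CCCCO2 | intermediate (not isolated)
17 | (9S)-9-chloro-9-[(4S,5S)-2,2-di-tert-butyl-4-methyl-5-(oxan-2-yloxy)-1,3,2-dioxasilinan-4-yl]-2-methylnon-2-en-6-yn-5-one | CC(C)=CCC(=O)C#CC[C@H](Cl)[C@@]1(C)O[Si](C(C)(C)C)(C(C)(C)C)OC[C@@H]1OC2CCCCO2 | intermediate
18 | (5S,9S)-9-chloro-9-[(4S,5S)-2,2-di-tert-butyl-4-methyl-5-(oxan-2-yloxy)-1,3,2-dioxasilinan-4-yl]-2-methylnon-2-en-6-yn-5-ol | CC(C)=CC[C@H](O)C#CC[C@H](Cl)[C@@]1(C)O[Si](C(C)(C)C)(C(C)(C)C)OC[C@@H]1OC2CCCCO2 | intermediate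
19 | (5S,6Z,9S)-9-chloro-9-[(4S,5S)-2,2-di-tert-butyl-4-methyl-5-(oxan-2-yloxy)-1,3,2-dioxasilinan-4-yl]-2-methyl-6-(tributylstannyl)nona-2,6-dien-5-ol | CC(C)=CC[C@H](O)/C(=C/C[C@H](Cl)[C@@]1(C)O[Si](C(C)(C)C)(C(C)(C)C)OC[C@@H]1OC2CCCCO2)[Sn](CCCC)(CCCC)CCCC | intermediate (not isolated)
20 | (5S,6Z,9S)-9-chloro-9-[(4S,5S)-2,2-di-tert-butyl-4-methyl-5-(oxan-2-yloxy)-1,3,2-dioxasilinan-4-yl]-6-iodo-2-methylnona-2,6-dien-5-ol | CC(C)=CC[C@H](O)/C(I)=C/C[C@H](Cl)[C@@]1(C)O[Si](C(C)(C)C)(C(C)(C)C)OC[C@@H]1OC2CCCCO2 | intermediate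
21 | (4S,5S)-2,2-di-tert-butyl-4-[(1S,3Z,5S)-1-chloro-5-hydroxy-4-iodo-8-methylnona-3,7-dien-1-yl]-4-methyl-1,3,2-dioxasilinan-5-ol | CC(C)=CC[C@H](O)/C(I)=C/C[C@H](Cl)[C@@]1(C)O[Si](C(C)(C)C)(C(C)(C)C)OC[C@@H]1O | intermediate
22 | (4S,5S)-2,2-di-tert-butyl-4-[(1S,3Z,5S)-1-chloro-4-iodo-8-methyl-5-{[(2Z)-2-methylbut-2-enoyl]oxy}nona-3,7-dien-1-yl]-4-methyl-1,3,2-dioxasilinan-5-yl (2Z)-2-methylbut-2-enoate | CC(C)=CC[C@H](OC(=O)/C(C)=C\C)/C(I)=C/C[C@H](Cl)[C@@]1(C)O[Si](C(C)(C)C)(C(C)(C)C)OC[C@@H]1OC(=O)/C(C)=C\C | intermediate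
23 | (2S,3S,4S,6Z,8S)-4-chloro-1,3-dihydroxy-7-iodo-3,11-dimethyldodeca-6,10-diene-2,8-diyl bis[(2Z)-2-methylbut-2-enoate] | CC(C)=CC[C@H](OC(=O)/C(C)=C\C)/C(I)=C/C[C@H](Cl)[C@@](C)(O)[C@@H](OC(=O)/C(C)=C\C)CO | intermediate
24 | (2R,3S,4S,6Z,8S)-4-chloro-3-hydroxy-7-iodo-3,11-dimethyl-1-oxododeca-6,10-diene-2,8-diyl bis[(2Z)-2-methylbut-2-enoate] | CC(C)=CC[C@H](OC(=O)/C(C)=C\C)/C(I)=C/C[C@H](Cl)[C@@](C)(O)[C@@H](OC(=O)/C(C)=C\C)C=O | intermediate
25 | (2R,3S,4S,6E,8S)-4-chloro-3-hydroxy-3,11-dimethyl-1-oxo-7-[(4,4,5,5-tetramethyl-1,3,2-dioxaborolan-2-yl)methyl]dodeca-6,10-diene-2,8-diyl bis[(2Z)-2-methylbut-2-enoate] | CC(C)=CC[C@H](OC(=O)/C(C)=C\C)/C(CB1OC(C)(C)C(C)(C)O1)=C/C[C@H](Cl)[C@@](C)(O)[C@@H](OC(=O)/C(C)=C\C)C=O | intermediate (not isolated)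
26 | pinacol borate of 27 at O1 (1-O-(4,4,5,5-tetramethyl-1,3,2-dioxaborolan-2-yl) derivative) | C=C([C@H](CC=C(C)C)OC(=O)/C(C)=C\C)[C@H]1C[C@H](Cl)[C@@](C)(O)[C@@H](OC(=O)/C(C)=C\C)[C@H]1OB2OC(C)(C)C(C)(C)O2 | intermediate (not isolated)
27 | (1S,2S,3S,4S,6R,8S)-4-chloro-1,3-dihydroxybisabola-7(14),10-diene-2,8-diyl bis[(2Z)-2-methylbut-2-enoate] | C=C([C@H](CC=C(C)C)OC(=O)/C(C)=C\C)[C@H]1C[C@H](Cl)[C@@](C)(O)[C@@H](OC(=O)/C(C)=C\C)[C@H]1O | intermediate
28 | CNP0158207.1, (1S,2S,3S,4S,6R,8S,10R)-4-chloro-10,11-epoxy-1,3-dihydroxybisabol-7(14)-ene-2,8-diyl bis[(2Z)-2-methylbut-2-enoate] | C=C([C@H](C[C@H]1OC1(C)C)OC(=O)/C(C)=C\C)[C@H]1C[C@H](Cl)[C@@](C)(O)[C@@H](OC(=O)/C(C)=C\C)[C@H]1O | target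

**Step count and risks**

Total: 17 steps. Longest linear sequence: 15 steps (1, 3–7, 9–17); steps 2 and 8 are one-step side branches.

Steps most likely to fail:

Step 16 (key step). The alkene geometry may be lost at palladium, which would give the trans C1/C6 diastereomer. The β‑hydroxy‑α‑acyloxy aldehyde may undergo retro‑aldol cleavage or reduction in the presence of zinc and palladium, and slow transmetalation may lead to protodehalogenation. The fallback sets out from 23 and returns at 27. The diol 23 is coupled with Me3SiCH2ZnCl and Pd(PPh3)4 (THF, 40 °C, no aldehyde present) to give the allylsilane diol F1. Dess–Martin oxidation gives the isolable allylsilane aldehyde F2. SnCl4 in CH2Cl2 at −78 °C then promotes an intramolecular Hosomi–Sakurai allylation in which tin bridges the C1 carbonyl and the C3 hydroxyl, placing the two oxygens 1,3‑syn as in the target with the alkenyl branch equatorial, and gives 27.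

Step 17. The trans‑diaxial chlorohydrin may close to the 3,4‑epoxide in the buffered medium, the C7=C14 methylene may be epoxidised competitively, and the ketone may be consumed by Baeyer–Villiger oxidation at the low pH required. The fallback sets out from 27 and returns at 28. tBu2Si(OTf)2 and 2,6‑lutidine bridge the axial C1 and C3 hydroxyls to give the 1,3‑silylene F3, which masks the chlorohydrin oxygen. A standard Shi epoxidation at pH 10.5 then gives the epoxy silylene F4, and Et3N·3HF in THF removes the silylene to give 28.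

Step 5. The Grignard reagent may enolise the α‑chloro, α′‑alkoxy, β′,γ′‑unsaturated ketone, causing epimerisation at C2 or C4 or migration of the vinyl double bond into conjugation, and chelation control may be incomplete. The fallback sets out from 7 and returns at 11; it removes the vinyl group before the ketone is made. Ozonolysis of 7 with NaBH4 work‑up passes through the hydroxy aldehyde F5 and gives the diol F6. TBDPSCl and imidazole protect the primary hydroxyl to give the silyl ether F7, and Dess–Martin oxidation gives the ketone F8, which can no longer conjugate. MeMgBr addition under the same chelation/Cornforth control gives the tertiary alcohol F9, and HF·pyridine returns diol 11.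

Further compounds
F1 | step 16 | (2S,3S,4S,6Z,8S)-4-chloro-1,3-dihydroxy-3,11-dimethyl-7-[(trimethylsilyl)methyl]dodeca-6,10-diene-2,8-diyl bis[(2Z)-2-methylbut-2-enoate] | CC(C)=CC[C@H](OC(=O)/C(C)=C\C)/C(C[Si](C)(C)C)=C/C[C@H](Cl)[C@@](C)(O)[C@@H](OC(=O)/C(C)=C\C)CO
F2 | step 16 | (2R,3S,4S,6Z,8S)-4-chloro-3-hydroxy-3,11-dimethyl-1-oxo-7-[(trimethylsilyl)methyl]dodeca-6,10-diene-2,8-diyl bis[(2Z)-2-methylbut-2-enoate] | CC(C)=CC[C@H](OC(=O)/C(C)=C\C)/C(C[Si](C)(C)C)=C/C[C@H](Cl)[C@@](C)(O)[C@@H](OC(=O)/C(C)=C\C)C=O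
F3 | step 17 | 1,3-O-(di-tert-butylsilanediyl) derivative of 27 | C=C([C@H](CC=C(C)C)OC(=O)/C(C)=C\C)[C@H]1C[C@H](Cl)[C@@](C)(O[Si]2(C(C)(C)C)C(C)(C)C)[C@@H](OC(=O)/C(C)=C\C)[C@H]1O2
F4 | step 17 | 1,3-O-(di-tert-butylsilanediyl) derivative of 28 (10R epoxide) | C=C([C@H](C[C@H]3OC3(C)C)OC(=O)/C(C)=C\C)[C@H]1C[C@H](Cl)[C@@](C)(O[Si]2(C(C)(C)C)C(C)(C)C)[C@@H](OC(=O)/C(C)=C\C)[C@H]1O2
F5 | step 5 | (2R,3R,4S)-4-chloro-3-hydroxy-2-(oxan-2-yloxy)hept-6-ynal | C#CC[C@H](Cl)[C@H](O)[C@@H](OC1CCCCO1)C=O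
F6 | step 5 | (2S,3R,4S)-4-chloro-2-(oxan-2-yloxy)hept-6-yne-1,3-diol | C#CC[C@H](Cl)[C@H](O)[C@@H](OC1CCCCO1)CO
F7 | step 5 | (2S,3R,4S)-1-[(tert-butyldiphenylsilyl)oxy]-4-chloro-2-(oxan-2-yloxy)hept-6-yn-3-ol | C#CC[C@H](Cl)[C@H](O)[C@@H](OC1CCCCO1)CO[Si](c2ccccc2)(c3ccccc3)C(C)(C)C
F8 | step 5 | (2S,4S)-1-[(tert-butyldiphenylsilyl)oxy]-4-chloro-2-(oxan-2-yloxy)hept-6-yn-3-one | C#CC[C@H](Cl)C(=O)[C@@H](OC1CCCCO1)CO[Si](c2ccccc2)(c3ccccc3)C(C)(C)C
F9 | step 5 | (2S,3S,4S)-1-[(tert-butyldiphenylsilyl)oxy]-4-chloro-3-methyl-2-(oxan-2-yloxy)hept-6-yn-3-ol | C#CC[C@H](Cl)[C@@](C)(O)[C@@H](OC1CCCCO1)CO[Si](c2ccccc2)(c3ccccc3)C(C)(C)C
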